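**Retrosynthetic overview**
1. 17 ⇒ tosylate 16 ⇒ 4-amino-3,5-dibromo compound 14. Both ring-B bromines lie meta to the OH, so they are placed ortho to a para-NH2 group that is then removed by hydrodediazoniation.
2. 14 ⇒ nitrophenol 10 by O-tosylation, NO2→NH2 reduction and double bromination.
3. Key disconnection: ring B of 10 ⇒ aryloxyacetone 6 (C6–C1–C2) + sodium nitromalonaldehyde 8 (C3–C4–C5). An intermolecular aldol condensation makes C5–C6, then a ring-closing aldol makes C2–C3 and the ring aromatises.
4. 6 ⇒ 3,5-dibromo-2-methoxyphenol 4 + chloroacetone 5. 4 ⇒ 3,5-dibromosalicylaldehyde 1 by O-methylation and Baeyer–Villiger oxidation. 8 ⇒ mucobromic acid 7.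
5. Ring order: ring A is bought fully brominated. Ring B is the only ring formed (step 5), and it is built on the ether oxygen already in place, so no diaryl-ether coupling is needed.

Assumption: the target has no stereocentre and its diaryl-ether axis rotates freely at room temperature, so it is achiral and no stereocontrol is needed.

**Step 1**
Reactants: 1 3,5-dibromo-2-hydroxybenzaldehyde
Product: 2 3,5-dibromo-2-methoxybenzaldehyde
Conditions: MeI, K2CO3, DMF, rt
Reagents that add atoms: iodomethane, CI
Why: Williamson O-methylation (SN2) of the acidic phenolate, with the aldehyde and aryl bromides inert to K2CO3/MeI.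

**Step 2**
Reactants: 2 3,5-dibromo-2-methoxybenzaldehyde
Product: 4 3,5-dibromo-2-methoxyphenol, via aryl formate 3 (not isolated)
Conditions: mCPBA, CH2Cl2, 40 °C; then MeOH, cat. conc. HCl, rt
Reagents that add atoms: mCPBA, OOC(=O)c1cccc(Cl)c1
Why: Baeyer–Villiger oxidation in which the ortho-alkoxy aryl group migrates in the Criegee adduct, followed by acid-catalysed transesterification of the labile aryl formate.

**Step 3**
Reactants: 4 3,5-dibromo-2-methoxyphenol; 5 chloroacetone
Product: 6 1-(3,5-dibromo-2-methoxyphenoxy)propan-2-one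
Conditions: K2CO3, acetone, reflux
Reagents that add atoms: none
Why: Williamson ether synthesis (SN2) of an unhindered phenolate on a very reactive α-chloroketone under base too weak for ketone self-condensation.

**Step 4**
Reactants: 7 mucobromic acid
Product: 8 sodium nitromalonaldehyde monohydrate
Conditions: NaNO2 (3.7 equiv), H2O/EtOH, 54 °C; cool to 0 °C; recrystallise from aq EtOH (impact-sensitive, so keep small and use promptly; also a catalogue item)
Reagents that add atoms: sodium nitrite, [Na+].[O-]N=O; water, O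
Why: Hill nitromalonaldehyde synthesis, in which nitrite replaces the vinylic bromide next to CHO by addition–elimination, water displaces the second bromide, and decarboxylation gives the resonance-stabilised anion that crystallises as its sodium salt.

**Step 5**
Reactants: 6 1-(3,5-dibromo-2-methoxyphenoxy)propan-2-one; 8 sodium nitromalonaldehyde monohydrate
Product: 10 2-(3,5-dibromo-2-methoxyphenoxy)-4-nitrophenol, via open-chain nitroenal 9 (not isolated)
Conditions: NaOH (1.1 equiv), EtOH/H2O 1:1, N2, 0 °C → rt, 3–5 d; then 2 M HCl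
Reagents that add atoms: none
Why: An intermolecular aldol condensation of the methyl-ketone enolate of 6 on one formyl group of 8 makes C5–C6, then ring-closing aldol condensation of the acidic ArO–CH2 on the second formyl group (C2–C3) and tautomerisation give the nitrophenolate irreversibly ([3+3] nitrophenol benzannulation), and because 8 is symmetric either order of bond formation gives the same single regioisomer with no stereocentre.

**Step 6**
Reactants: 10 2-(3,5-dibromo-2-methoxyphenoxy)-4-nitrophenol
Product: 11 2-(3,5-dibromo-2-methoxyphenoxy)-4-nitrophenyl 4-methylbenzenesulfonate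
Conditions: TsCl, Et3N, CH2Cl2, 0 °C → rt
Reagents that add atoms: 4-toluenesulfonyl chloride, Cc1ccc(cc1)S(=O)(=O)Cl
Why: O-sulfonylation of the acidic nitrophenol, which switches off the ortho/para-directing power of this oxygen, protects the later aminophenol from oxidation, and avoids the solvolysis of a 4-nitrophenyl carboxylate.

**Step 7**
Reactants: 11 2-(3,5-dibromo-2-methoxyphenoxy)-4-nitrophenyl 4-methylbenzenesulfonate
Product: 12 4-amino-2-(3,5-dibromo-2-methoxyphenoxy)phenyl 4-methylbenzenesulfonate
Conditions: Fe powder, AcOH/EtOH/H2O, 70 °C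
Reagents that add atoms: none
Why: Béchamp-type dissolving-metal nitro reduction, which leaves C–Br bonds, the sulfonate and both ethers untouched.

**Step 8**
Reactants: 12 4-amino-2-(3,5-dibromo-2-methoxyphenoxy)phenyl 4-methylbenzenesulfonate
Product: 14 4-amino-3,5-dibromo-2-(3,5-dibromo-2-methoxyphenoxy)phenyl 4-methylbenzenesulfonate, via monobromoaniline 13 (not isolated)
Conditions: NBS (2.1 equiv), MeCN, dark, 0 °C → rt
Reagents that add atoms: N-bromosuccinimide, O=C1CCC(=O)N1Br
Why: Electrophilic aromatic bromination controlled by the free NH2, whose para position is blocked, so C5 and then C3 (also para and ortho to the ether oxygen) react while dibrominated ring A and the sulfonyl-bearing tolyl ring are far too deactivated.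

**Step 9**
Reactants: 14 4-amino-3,5-dibromo-2-(3,5-dibromo-2-methoxyphenoxy)phenyl 4-methylbenzenesulfonate
Product: 16 3,5-dibromo-2-(3,5-dibromo-2-methoxyphenoxy)phenyl 4-methylbenzenesulfonate, via diazonium hydrogensulfate 15 (not isolated)
Conditions: NaNO2, conc. H2SO4/AcOH, 0–5 °C; then 50% aq H3PO2, cat. Cu2O, 0 °C → rt
Reagents that add atoms: sodium nitrite, [Na+].[O-]N=O; sulfuric acid, OS(=O)(=O)O (both stand only in 15, nothing of them remains in 16)
Why: Diazotisation with nitrosylsulfuric acid (needed for the weakly basic 2,6-dibromoaniline) followed by hypophosphorous-acid hydrodediazoniation (radical chain), run chloride-free so that the bromines ortho to N2+ are not exchanged.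

**Step 10**
Reactants: 16 3,5-dibromo-2-(3,5-dibromo-2-methoxyphenoxy)phenyl 4-methylbenzenesulfonate
Product: 17 3,5-dibromo-2-(3,5-dibromo-2-methoxyphenoxy)phenol
Conditions: 2 M aq NaOH, 1,4-dioxane, 80 °C; then 1 M HCl
Reagents that add atoms: none
Why: Alkaline sulfonate hydrolysis (hydroxide attack at sulfur) releases a stabilised dibromophenolate, and since ring A carries no activating group and no halogen ortho to the ether oxygen, neither Smiles migration nor dioxin closure competes.

**Compound list**
1 | 3,5-dibromo-2-hydroxybenzaldehyde (3,5-dibromosalicylaldehyde) | O=Cc1cc(Br)cc(Br)c1O | starting material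
2 | 3,5-dibromo-2-methoxybenzaldehyde | O=Cc1cc(Br)cc(Br)c1OC | intermediate
3 | 3,5-dibromo-2-methoxyphenyl formate (not isolated) | O=COc1cc(Br)cc(Br)c1OC | intermediate
4 | 3,5-dibromo-2-methoxyphenol | Oc1cc(Br)cc(Br)c1OC | intermediate
5 | chloroacetone (1-chloropropan-2-one) | CC(=O)CCl | starting material
6 | 1-(3,5-dibromo-2-methoxyphenoxy)propan-2-one | CC(=O)COc1cc(Br)cc(Br)c1OC | intermediate
7 | mucobromic acid, (2Z)-2,3-dibromo-4-oxobut-2-enoic acid (cyclic lactol in the solid) | O=C/C(Br)=C(/Br)C(=O)O | starting material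
8 | sodium nitromalonaldehyde monohydrate (drawn as the nitronate) | O=CC(C=O)=[N+]([O-])[O-].[Na+].O | intermediate
9 | (E)-6-(3,5-dibromo-2-methoxyphenoxy)-2-nitro-5-oxohex-2-enal (not isolated; one tautomer drawn, equilibrates through its dienolate) | O=C/C([N+](=O)[O-])=C\CC(=O)COc1cc(Br)cc(Br)c1OC | intermediate
10 | 2-(3,5-dibromo-2-methoxyphenoxy)-4-nitrophenol | Oc1ccc(cc1Oc1cc(Br)cc(Br)c1OC)[N+](=O)[O-] | intermediate
11 | 2-(3,5-dibromo-2-methoxyphenoxy)-4-nitrophenyl 4-methylbenzenesulfonate | Cc1ccc(cc1)S(=O)(=O)Oc1ccc(cc1Oc1cc(Br)cc(Br)c1OC)[N+](=O)[O-] | intermediate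
12 | 4-amino-2-(3,5-dibromo-2-methoxyphenoxy)phenyl 4-methylbenzenesulfonate | Cc1ccc(cc1)S(=O)(=O)Oc1ccc(N)cc1Oc1cc(Br)cc(Br)c1OC | intermediate
13 | 4-amino-5-bromo-2-(3,5-dibromo-2-methoxyphenoxy)phenyl 4-methylbenzenesulfonate (not isolated) | Cc1ccc(cc1)S(=O)(=O)Oc1cc(Br)c(N)cc1Oc1cc(Br)cc(Br)c1OC | intermediate
14 | 4-amino-3,5-dibromo-2-(3,5-dibromo-2-methoxyphenoxy)phenyl 4-methylbenzenesulfonate | Cc1ccc(cc1)S(=O)(=O)Oc1cc(Br)c(N)c(Br)c1Oc1cc(Br)cc(Br)c1OC | intermediate
15 | 2,6-dibromo-3-(3,5-dibromo-2-methoxyphenoxy)-4-(tosyloxy)benzenediazonium hydrogensulfate (not isolated) | Cc1ccc(cc1)S(=O)(=O)Oc1cc(Br)c([N+]#N)c(Br)c1Oc1cc(Br)cc(Br)c1OC.OS(=O)(=O)[O-] | intermediate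
16 | 3,5-dibromo-2-(3,5-dibromo-2-methoxyphenoxy)phenyl 4-methylbenzenesulfonate | Cc1ccc(cc1)S(=O)(=O)Oc1cc(Br)cc(Br)c1Oc1cc(Br)cc(Br)c1OC | intermediate
17 | 3,5-dibromo-2-(3,5-dibromo-2-methoxyphenoxy)phenol (achiral) | COc1c(Br)cc(Br)cc1Oc1c(O)cc(Br)cc1Br | target

**Total step count:** 10.
**Longest linear sequence:** 9 steps (1, 2, 3, 5, 6, 7, 8, 9, 10). Step 4 is a one-step side branch.

**Three steps most likely to fail**

Step 5 is the ring-B benzannulation. The electrophile is a delocalised anion and 6 is hydrophobic, so the reaction may be slow or lose material to self-condensation of 6. The fallback sets out from 4 and comes back at 10. Compound 4 is heated with 2-fluorobenzaldehyde (K2CO3, DMAc, 130 °C, SNAr ortho to CHO) to give 2-(3,5-dibromo-2-methoxyphenoxy)benzaldehyde F1. Baeyer–Villiger oxidation with mCPBA in CH2Cl2 gives 2-(3,5-dibromo-2-methoxyphenoxy)phenyl formate F2. Acidic methanol cleaves this to 2-(3,5-dibromo-2-methoxyphenoxy)phenol F3. Nitration with 1 equiv HNO3 in AcOH at 0–10 °C goes para to the free OH, and the minor 6-nitro isomer is removed by chromatography, which delivers 10.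

Step 9 is the deamination. The amine is weakly basic and doubly ortho-hindered, so reduction of the diazonium salt can be diverted to phenol or azo products. The fallback sets out from 14 and comes back at 16. Compound 14 is diazotised as before to 15 and poured into aqueous KI to give 3,5-dibromo-2-(3,5-dibromo-2-methoxyphenoxy)-4-iodophenyl 4-methylbenzenesulfonate F4. Iodine–magnesium exchange (iPrMgCl·LiCl, THF, −78 °C) is selective for iodine over bromine and gives [2,6-dibromo-3-(3,5-dibromo-2-methoxyphenoxy)-4-(tosyloxy)phenyl]magnesium chloride F5. This is protonated with MeOH at −78 °C, before any aryne formation, to give 16.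

Step 2 is the Baeyer–Villiger oxidation of the aldehyde. On this electron-poor ring with a twisted methoxy group, hydride migration could give the benzoic acid instead of the formate. The fallback sets out from 2 and comes back at 4. MeMgBr (THF, −78 → 0 °C) gives racemic 1-(3,5-dibromo-2-methoxyphenyl)ethan-1-ol F6. Dess–Martin oxidation gives 1-(3,5-dibromo-2-methoxyphenyl)ethan-1-one F7. Baeyer–Villiger oxidation with trifluoroperacetic acid (urea·H2O2, TFAA, Na2HPO4, CH2Cl2) now lets only aryl compete with methyl and gives 3,5-dibromo-2-methoxyphenyl acetate F8. K2CO3/MeOH then delivers 4.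

**Further compounds**
F1 | step 5 | 2-(3,5-dibromo-2-methoxyphenoxy)benzaldehyde | O=Cc1ccccc1Oc1cc(Br)cc(Br)c1OC
F2 | step 5 | 2-(3,5-dibromo-2-methoxyphenoxy)phenyl formate | O=COc1ccccc1Oc1cc(Br)cc(Br)c1OC
F3 | step 5 | 2-(3,5-dibromo-2-methoxyphenoxy)phenol | Oc1ccccc1Oc1cc(Br)cc(Br)c1OC
F4 | step 9 | 3,5-dibromo-2-(3,5-dibromo-2-methoxyphenoxy)-4-iodophenyl 4-methylbenzenesulfonate | Cc1ccc(cc1)S(=O)(=O)Oc1cc(Br)c(I)c(Br)c1Oc1cc(Br)cc(Br)c1OC
F5 | step 9 | [2,6-dibromo-3-(3,5-dibromo-2-methoxyphenoxy)-4-(tosyloxy)phenyl]magnesium chloride | Cc1ccc(cc1)S(=O)(=O)Oc1cc(Br)c([Mg]Cl)c(Br)c1Oc1cc(Br)cc(Br)c1OC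
F6 | step 2 | 1-(3,5-dibromo-2-methoxyphenyl)ethan-1-ol (racemic) | CC(O)c1cc(Br)cc(Br)c1OC
F7 | step 2 | 1-(3,5-dibromo-2-methoxyphenyl)ethan-1-one | CC(=O)c1cc(Br)cc(Br)c1OC
F8 | step 2 | 3,5-dibromo-2-methoxyphenyl acetate | CC(=O)Oc1cc(Br)cc(Br)c1OC
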